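## Structural features

The target is a C2-symmetric C40 carotenoid. Two identical, fully saturated 1,1,5-trimethylcyclohexane end groups are joined through C6 and C6' by an all-E nonaene (C7 to C7') with methyl branches at C9, C13, C13' and C9'. Each ring carries four contiguous stereocentres, C3 (R, free hydroxyl), C4 (S, hydrogen sulfate), C5 (R, methyl) and C6 (R, polyene), and the quaternary C1 stands directly beside C6. O3 and O4 are cis to each other and trans to the C5 methyl, which is trans to the C6 side chain. In the preferred chair the chain, the methyl and O4 are equatorial, while O3 is axial and 1,3-diaxial to one C1 methyl. The fragile parts are the nonaene (light, oxygen, acid, electrophiles) and the secondary sulfate monoesters, which are strongly acidic, very polar and solvolytically labile and therefore have to come last. The difficulty is threefold: a stereotetrad next to a quaternary carbon, an E-selective link between the hindered C6 position and the polyene, and a monosulfation that must choose O4 over O3 twice. The key step uses the C2 methylene/C3,C4-cis-diol segment, which corresponds to C2, C3 and C4 of (–)-quinic acid. The enone made from that acid leaves C5 (β-carbon) and C6 (α-carbon) open for the methyl group and for C7, and keeps the C1 carbonyl as the site of the later gem-dimethyl group.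

## Logic of the disconnections

**24 to 22.** The two O4–S bonds are cut first, because the sulfate is the only charged, acid-labile function and would burden every earlier operation. This leaves a neutral, lipophilic tetrol. The forward step must choose the equatorial O4 over the axial O3 at both ends, which is arranged through the tin acetal 23.

**22 to 21.** The four C–O bonds of the two ketals are cut. The ketal is the stereocontrol element far upstream and the only diol protection the rings ever need, so no protecting-group exchange enters the route. The demand is a ketal cleavage mild enough for a nonaene.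

**21 to 18 and 19.** The C7=C8 and C7'=C8' double bonds are cut in a two-directional way. The central C20 unit 19 is purchasable with its seven E double bonds already defined, so the C40 problem shrinks to one C10 ring unit used twice. The forward step must form two E-disubstituted alkenes from a β-branched sulfonyl carbanion, passing through 20, with base-stable spectators.

**18 to 14 and 15.** The C7–S bond is cut (oxidation level adjusted through 17 and 16). Sulfur is introduced only after the zinc carbenoid and platinum steps, which it would disturb. The demand is an SN2 displacement at the β-branched primary C7 and an oxidation that leaves the ketal alone.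

**14 to 10.** After removal of the silyl group (13), the gem-dimethyl group is traced back through the spirocyclopropane 12 and the methylidene 11 to the C1 carbonyl of 10. The cuts are the cyclopropane C–C bond opened by hydrogen, the two C–C bonds made by carbene transfer, and the C1=CH2 bond. The quaternary centre is thus reduced to a ketone, which is exactly what the key step needs as its activating group. Every forward reagent must be non-basic, because O3 and O7 are both β to C1.

**10 to 9.** The O7–Si bond is cut. The silyl ether only serves to stop retro-aldol cleavage and dehydration of the β-hydroxy ketone during the C1 chemistry.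

**9 to 6.** The C5–CH3 and C6–C7 bonds are cut together, removing two stereocentres and two carbons in one operation and leaving a known enone. The forward step, through 7 and 8, must deliver methyl anti to O4, keep the enolate across C1=C6, and add one molecule of formaldehyde anti to the new methyl.

**6 to 1.** The C5=C6 double bond is traced to the β-hydroxy ketone 4 (through 5). The C1 carbonyl is traced to the diol 3 with its extra carbon, 3 to the lactone 2, and 2 to 1. The cuts are a C5–O bond, the bond to the former carboxyl carbon, and the ketal and lactone C–O bonds. The gain is a cheap chiral-pool start that already contains C2, C3 and C4 in the right configuration. The demand is an elimination that expels O5 but not O3.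

## Other disconnections considered

**Alternative 1:** The ring is cut at C1–C2 and C5–C6, a [4+2] retron in which a C3=C4 double bond stands in for the diol.

- Forward step: (E)-penta-1,3-diene A2 and 2,2,2-trifluoroethyl 3-methylbut-2-enoate A3 would combine under a proline-derived B-aryl oxazaborolidine activated by AlBr3 to the cis (endo) cyclohexene ester A1.
- In its favour: carbocycle, gem-dimethyl group, C5 methyl and the C7 carbon arise in one catalytic step from achiral bulk chemicals. On the carbon skeleton this is better than the chosen plan, which spends four steps on reaching 6 and three on the C1 methyl groups.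
- Against it: a β,β-disubstituted enoate is among the least reactive dienophiles even with a cationic Lewis acid. A1 has C5 as in the target but C6 epimeric, so base equilibration to the trans ester A4 would have to follow. The C3,C4-diol would then have to be added to the face of the alkene that carries the pseudo-axial C1 methyl (in the target O3 is 1,3-diaxial to it), so a simple osmylation is expected to prefer the wrong face.
- Comparison: on structure the alternative is better at C1 and equal at C5, but worse at C3, C4 and C6, which the chosen plan inherits from 1 or sets under strong substrate control. On mechanism a reagent-controlled cycloaddition competes with a substrate-controlled conjugate addition, and the two are equal in principle. On step economy the alternative could be three or four steps shorter to the stage of 14, but only if the dihydroxylation were face-selective; otherwise the gain is lost.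

**Alternative 2:** The polyene is cut at C10–C11 and C10'–C11' and at both C9–CH3 bonds.

- Forward step: two molecules of the ring enyne A6 would undergo Cp2ZrCl2-catalysed syn-methylalumination with AlMe3, and the alkenylalanes would couple in the same flask with the pentaene diiodide A7 under Pd(PPh3)4 (zerovalent palladium) and ZnCl2 to give the tetrakis(silyl) ether A5.
- In its favour: every double-bond geometry is programmed (C9=C10 by syn-carbometalation, C11=C12 by the iodide). This is better than the Julia–Kocienski step of the chosen plan on polyene stereocontrol. The silyl ethers of A5 fall to fluoride, which is also better than an acid-labile ketal at the C40 stage. Convergence and use of the symmetry are equal.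
- Against it: the cut does nothing for the ring. A6 needs the same four stereocentres and quaternary carbon, so a ring synthesis such as steps 1 to 10 would be required anyway, followed by homologation of C7 to an E-enyne in which C7=C8 is still made by olefination. A7 is a light-sensitive diiodide that must be prepared, whereas 19 is purchased. AlMe3 is pyrophoric and Lewis acidic, which forces the ketal to be exchanged for silyl ethers.
- Comparison: mechanistically cleaner for the chain, structurally silent on the rings, and about five steps longer overall.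

**Alternative 3:** The ring is cut at C4–C5 and C1–C6.

- Forward step: 4-methyl-2-(trimethylsilyloxy)penta-1,3-diene A9 would add through its terminal carbon to the β-carbon of (E)-3-(but-2-enoyl)oxazolidin-2-one A10 under [Cu(t-Bu-box)](SbF6)2 (divalent copper). The resulting imide enolate would close onto the dimethyl-substituted enone carbon to give the trans keto imide A8.
- In its favour: C5 and C6 arise trans and in the right absolute sense by catalysis (equal to the chosen plan on these two centres). The gem-dimethyl group is in place from the start (better). The acyl group is the C7 handle and the C3 ketone marks the position of O3.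
- Against it: the ring-closing Michael addition must form a bond to a fully substituted β-carbon and is expected to be slow and reversible. O4 is missing altogether: α-oxygenation of the C3 ketone must choose C4 over C2 and the face anti to the C5 methyl, and the ketone must then be reduced to the axial alcohol.
- Comparison: the alternative creates C5/C6 by reagent control and leaves C3/C4 to uncertain substrate control, whereas the chosen plan inherits C3/C4 and creates C5/C6 under the influence of the ketal. Step economy to the stage of 22 is roughly equal.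

Key step: step 5

Remarks on the chemistry, made before the steps:

- **Numbering.** Ring locants in all names follow the target: C1 is the carbonyl carbon and later the gem-dimethyl carbon, C2 the methylene, C3 and C4 the oxygenated carbons, C5 the methyl-bearing carbon, C6 the carbon that carries C7.
- **Configuration check.** The (4S,5R) enone 6 that follows from 1, the (3R,4S,5R,6S) ketone 9 and the (3R,4S,5R,6R) end groups of 24 describe one and the same spatial arrangement. The change of the C6 descriptor is a priority effect only. No structure needed correction.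
- **Design choice for the key step.** The isopropylidene ketal is kept on the enone because it controls C5 and is the only diol protection needed. The enolate is moved to zinc and quenched cold and acidic, because after the aldol step C2–H is acidic and O3 is β to the carbonyl.
- **Assumption.** The target is written as the free bis(hydrogen sulfate). It would be isolated and stored as its disodium salt after ion exchange; the neutral formula is used for the same substance.

## Route

Step 1
Reactants: 1 (–)-quinic acid
Product: 2 3,4-O-isopropylidenequinic acid 1,5-lactone (tertiary 1-OH free; configuration of 1)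
Conditions: Me2C(OMe)2, TsOH·H2O (cat.), acetone, reflux
Reagents that add atoms: 2,2-dimethoxypropane, COC(C)(C)OC
Why: Acid-catalysed ketalisation takes the only cis-1,2-diol (O3/O4) while the carboxyl group, cis to O5, lactonises (acetonide–lactone formation); no stereocentre is touched.

Step 2
Reactants: 2 3,4-O-isopropylidenequinic acid 1,5-lactone
Product: 3 1-(hydroxymethyl)-3,4-O-isopropylidenecyclohexane-1,3,4,5-tetrol (quinic acid numbering; 1-OH, O3 and O4 on one face, 5-OH on the other)
Conditions: NaBH4, EtOH, 0 °C → rt
Reagents that add atoms: none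
Why: Borohydride reduction of the strained α-hydroxy γ-lactone should give the primary alcohol and set O5 free; the ketal is inert.

Step 3
Reactants: 3 1-(hydroxymethyl)-3,4-O-isopropylidenecyclohexane-1,3,4,5-tetrol
Product: 4 (3R,4S,5R)-5-hydroxy-3,4-(isopropylidenedioxy)cyclohexan-1-one
Conditions: NaIO4, pH 7 phosphate buffer, 0 °C
Reagents that add atoms: none
Why: Periodate glycol cleavage of the tertiary/primary 1,2-diol removes the former carboxyl carbon as formaldehyde and leaves the C1 ketone; the 5-OH has no free vicinal hydroxyl and stays.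

Step 4
Reactants: 4 (3R,4S,5R)-5-hydroxy-3,4-(isopropylidenedioxy)cyclohexan-1-one
Product: 6 (4S,5R)-4,5-(isopropylidenedioxy)cyclohex-2-en-1-one [target numbering: (3R,4S)-3,4-(isopropylidenedioxy)cyclohex-5-en-1-one], via mesylate 5 (not isolated)
Conditions: MsCl, Et3N, CH2Cl2, 0 °C
Reagents that add atoms: none
Why: Mesylation of the β-hydroxyl and E1cB elimination through the C1=C6 enolate should give the conjugated enone; the sulfonate leaves far more readily than the ketal oxygen O3, so short exposure at 0 °C keeps the diol segment intact.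

Step 5
Reactants: 6 (4S,5R)-4,5-(isopropylidenedioxy)cyclohex-2-en-1-one
Product: 9 (3R,4S,5R,6S)-6-(hydroxymethyl)-5-methyl-3,4-(isopropylidenedioxy)cyclohexan-1-one, via lithium enolate 7 (not isolated), via chlorozinc enolate 8 (not isolated)
Conditions: Me2CuLi (from MeLi, CuI), Et2O, −78 °C; ZnCl2, THF, −78 °C; CH2O (monomer in THF, from cracked paraformaldehyde), −78 → −40 °C; AcOH, then aq. NH4Cl
Reagents that add atoms: lithium dimethylcuprate, [Li+].C[Cu-]C; formaldehyde, C=O
Why: The soft cuprate adds 1,4 to 6 through a copper–alkene π-complex and a β-cuprio enolate; in the cis-fused bicycle the C4–O bond is pseudo-axial and the dioxolane covers one face, so the methyl group is placed on C5 anti to O4 by axial attack on the open face, which fixes C5 as R. The enolate forms only across C1=C6 (7) and is moved to zinc (8), which slows proton transfer to C2 and with it the loss of O3 by β-elimination. Aldol addition of 8 to monomeric formaldehyde should then form C6–C7 on the face opposite the new methyl and give the trans-diequatorial 5,6-arrangement, which is also the thermodynamic one for this epimerisable centre. The closest known reaction type is the three-component enone coupling, an organocopper conjugate addition followed by aldehyde trapping of the regiospecific enolate, for which formaldehyde is an established electrophile. No ring is closed: the carbocycle with C2, C3 and C4 is carried over unchanged from 1. C5 is controlled by the ketal-bearing C4 and C6 by the C5 methyl, both by substrate control. The step needs 1,4- over 1,2-addition (secured by the cuprate), facial selectivity (secured by the cis-fused ketal) and a single hydroxymethylation without enolate equilibration (secured by low temperature, the zinc counter-ion and the acidic quench at −78 °C).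

Step 6
Reactants: 9 (3R,4S,5R,6S)-6-(hydroxymethyl)-5-methyl-3,4-(isopropylidenedioxy)cyclohexan-1-one
Product: 10 (3R,4S,5R,6S)-6-[(tert-butyldimethylsilyloxy)methyl]-5-methyl-3,4-(isopropylidenedioxy)cyclohexan-1-one
Conditions: TBSCl, imidazole, DMF, 0 °C → rt
Reagents that add atoms: tert-butyldimethylsilyl chloride, CC(C)(C)[Si](C)(C)Cl
Why: Silylation of the primary aldol hydroxyl under weakly basic conditions blocks retro-aldol cleavage and dehydration in the following steps; the C6 centre is already the thermodynamic epimer.

Step 7
Reactants: 10 (3R,4S,5R,6S)-6-[(tert-butyldimethylsilyloxy)methyl]-5-methyl-3,4-(isopropylidenedioxy)cyclohexan-1-one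
Product: 11 (3R,4S,5R,6R)-6-[(tert-butyldimethylsilyloxy)methyl]-5-methyl-1-methylidene-3,4-(isopropylidenedioxy)cyclohexane
Conditions: Cp2TiMe2, toluene/THF, 65 °C, dark
Reagents that add atoms: dimethyltitanocene, C[Ti+2]C.c1cc[cH-]c1.c1cc[cH-]c1
Why: Thermolysis of Cp2TiMe2 gives the titanium methylidene, which methylenates the ketone through an oxatitanacyclobutane (Petasis methylenation); the reagent is non-basic, so neither O3 nor O7 is eliminated and C6 is not epimerised.

Step 8
Reactants: 11 (3R,4S,5R,6R)-6-[(tert-butyldimethylsilyloxy)methyl]-5-methyl-1-methylidene-3,4-(isopropylidenedioxy)cyclohexane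
Product: 12 spiro[cyclopropane-1,1'-cyclohexane] carrying 3,4-(isopropylidenedioxy), 5-methyl and 6-[(tert-butyldimethylsilyloxy)methyl] groups on the six-membered ring, (3R,4S,5R,6R)
Conditions: Et2Zn, CH2I2, CH2Cl2, 0 °C → rt
Reagents that add atoms: diiodomethane, ICI
Why: Simmons–Smith cyclopropanation (Furukawa variant) of the 1,1-disubstituted alkene; the spiro carbon carries two identical CH2 arms, so no new stereocentre arises.

Step 9
Reactants: 12 the spirocyclopropane
Product: 13 (3R,4S,5R,6R)-6-[(tert-butyldimethylsilyloxy)methyl]-3,4-(isopropylidenedioxy)-1,1,5-trimethylcyclohexane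
Conditions: H2 (4 atm), PtO2, AcOH, rt
Reagents that add atoms: none
Why: Hydrogenolysis of a 1,1-dialkylcyclopropane over platinum cleaves the least hindered CH2–CH2 bond and should leave two methyl groups on C1; ketal and silyl ether tolerate anhydrous acetic acid at room temperature.

Step 10
Reactants: 13 (3R,4S,5R,6R)-6-[(tert-butyldimethylsilyloxy)methyl]-3,4-(isopropylidenedioxy)-1,1,5-trimethylcyclohexane
Product: 14 [(3R,4S,5R,6R)-3,4-(isopropylidenedioxy)-1,1,5-trimethylcyclohex-6-yl]methanol
Conditions: Bu4NF, THF, rt
Reagents that add atoms: none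
Why: Fluoride cleaves the Si–O bond selectively; the ketal is untouched.

Step 11
Reactants: 14 [(3R,4S,5R,6R)-3,4-(isopropylidenedioxy)-1,1,5-trimethylcyclohex-6-yl]methanol; 15 1-phenyl-1H-tetrazole-5-thiol
Product: 16 1-phenyl-5-{[(3R,4S,5R,6R)-3,4-(isopropylidenedioxy)-1,1,5-trimethylcyclohex-6-yl]methylthio}-1H-tetrazole
Conditions: PPh3, DIAD, THF, 0 °C → rt
Reagents that add atoms: none
Why: Mitsunobu thioetherification: the acidic thiol displaces the oxyphosphonium group at the primary C7 by SN2; β-branching slows but does not prevent attack by the highly nucleophilic thiolate, and no stereocentre is involved.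

Step 12
Reactants: 16 the C7 sulfide
Product: 18 1-phenyl-5-{[(3R,4S,5R,6R)-3,4-(isopropylidenedioxy)-1,1,5-trimethylcyclohex-6-yl]methylsulfonyl}-1H-tetrazole, via sulfoxide 17 (not isolated)
Conditions: 30% H2O2, (NH4)6Mo7O24·4H2O (cat.), EtOH, 0 °C → rt
Reagents that add atoms: hydrogen peroxide, OO
Why: Molybdate-catalysed peroxide oxidation takes the sulfide through the sulfoxide to the sulfone; the medium is only weakly acidic, so the ketal survives.

Step 13
Reactants: 18 the C7 sulfone (2.3 equiv); 19 crocetin dialdehyde
Product: 21 (3R,4S,5R,6R,3'R,4'S,5'R,6'R)-3,4:3',4'-di-O-isopropylidene-5,6,5',6'-tetrahydro-β,β-carotene-3,4,3',4'-tetrol (all-E), via C30 apo-aldehyde 20 (not isolated)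
Conditions: KN(SiMe3)2, DME/THF, −60 °C → rt, dark, Ar
Reagents that add atoms: none
Why: Double Julia–Kocienski olefination: the potassium sulfonyl carbanion adds to each aldehyde, and Smiles rearrangement with loss of SO2 and the tetrazolone forms C7=C8 and C7'=C8'; the potassium counter-ion in a polar ether favours the E alkene. Any 7Z isomer can be converged on the all-E compound by thermal equilibration during crystallisation.

Step 14
Reactants: 21 the C40 bis-acetonide
Product: 22 (3R,4S,5R,6R,3'R,4'S,5'R,6'R)-5,6,5',6'-tetrahydro-β,β-carotene-3,4,3',4'-tetrol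
Conditions: CSA (cat.), MeOH/CH2Cl2, 0 °C → rt, dark, Ar; Et3N quench
Reagents that add atoms: none
Why: Acid-catalysed transketalisation to methanol frees both cis-diols; catalytic sulfonic acid in methanol is the usual way to remove ketals next to conjugated polyenes, and the rings have no allylic leaving group that would ionise.

Step 15
Reactants: 22 the C40 tetrol
Product: 24 (3R,4S,5R,6R,3'R,4'S,5'R,6'R)-5,6,5',6'-tetrahydro-β,β-carotene-3,4,3',4'-tetrol 4,4'-bis(hydrogen sulfate), via bis-stannylene acetal 23 (not isolated)
Conditions: Bu2SnO, MeOH/toluene, 60 °C, then evaporation; Me3N·SO3, 1,4-dioxane, rt, dark; Dowex 50W (Na+ form), MeOH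
Reagents that add atoms: sulfur trioxide–trimethylamine complex, C[N+](C)(C)S(=O)(=O)[O-]
Why: Stannylene-directed sulfation: in the dibutylstannylene acetal of a cis-diol the equatorial oxygen is the more nucleophilic, here O4, while the axial O3 is also shielded by the syn-axial C1 methyl; the mild SO3–amine complex leaves the polyene alone and no stereocentre is changed.

## Compound list

1 | (–)-quinic acid | C1[C@H]([C@H]([C@@H](C[C@@]1(C(=O)O)O)O)O)O | starting material
2 | 3,4-O-isopropylidenequinic acid 1,5-lactone | C1[C@H]([C@H]([C@@H](C[C@@]1(C2=O)O)O2)OC3(C)C)O3 | intermediate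
3 | 1-(hydroxymethyl)-3,4-O-isopropylidenecyclohexane-1,3,4,5-tetrol (configuration of 1) | C1[C@H]([C@H]([C@@H](C[C@@]1(CO)O)O)OC2(C)C)O2 | intermediate
4 | (3R,4S,5R)-5-hydroxy-3,4-(isopropylidenedioxy)cyclohexan-1-one | O=C1C[C@@H](O)[C@H](OC2(C)C)[C@H](O2)C1 | intermediate
5 | 5-O-methanesulfonate of 4 (configuration unchanged) | O=C1C[C@@H](OS(C)(=O)=O)[C@H](OC2(C)C)[C@H](O2)C1 | intermediate (not isolated)
6 | (4S,5R)-4,5-(isopropylidenedioxy)cyclohex-2-en-1-one | O=C1C=C[C@H](OC2(C)C)[C@H](O2)C1 | intermediate
7 | lithium (3R,4S,5R)-5-methyl-3,4-(isopropylidenedioxy)cyclohex-1(6)-en-1-olate | [Li+].[O-]C1=C[C@@H](C)[C@H](OC2(C)C)[C@H](O2)C1 | intermediate (not isolated)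
8 | chlorozinc enolate corresponding to 7 | Cl[Zn]OC1=C[C@@H](C)[C@H](OC2(C)C)[C@H](O2)C1 | intermediate (not isolated)
9 | (3R,4S,5R,6S)-6-(hydroxymethyl)-5-methyl-3,4-(isopropylidenedioxy)cyclohexan-1-one | OC[C@@H]1[C@@H](C)[C@H](OC2(C)C)[C@H](O2)CC1=O | intermediate
10 | (3R,4S,5R,6S)-6-[(tert-butyldimethylsilyloxy)methyl]-5-methyl-3,4-(isopropylidenedioxy)cyclohexan-1-one | CC(C)(C)[Si](C)(C)OC[C@@H]1[C@@H](C)[C@H](OC2(C)C)[C@H](O2)CC1=O | intermediate
11 | (3R,4S,5R,6R)-6-[(tert-butyldimethylsilyloxy)methyl]-5-methyl-1-methylidene-3,4-(isopropylidenedioxy)cyclohexane | CC(C)(C)[Si](C)(C)OC[C@@H]1[C@@H](C)[C@H](OC2(C)C)[C@H](O2)CC1=C | intermediate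
12 | (3R,4S,5R,6R) spirocyclopropane at C1 of the silyl ether ketal | CC(C)(C)[Si](C)(C)OC[C@@H]1[C@@H](C)[C@H](OC2(C)C)[C@H](O2)CC13CC3 | intermediate
13 | (3R,4S,5R,6R)-6-[(tert-butyldimethylsilyloxy)methyl]-3,4-(isopropylidenedioxy)-1,1,5-trimethylcyclohexane | CC(C)(C)[Si](C)(C)OC[C@@H]1[C@@H](C)[C@H](OC2(C)C)[C@H](O2)CC1(C)C | intermediate
14 | [(3R,4S,5R,6R)-3,4-(isopropylidenedioxy)-1,1,5-trimethylcyclohex-6-yl]methanol | OC[C@@H]1[C@@H](C)[C@H](OC2(C)C)[C@H](O2)CC1(C)C | intermediate
15 | 1-phenyl-1H-tetrazole-5-thiol | Sc1nnnn1-c1ccccc1 | starting material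
16 | 1-phenyl-5-{[(3R,4S,5R,6R)-3,4-(isopropylidenedioxy)-1,1,5-trimethylcyclohex-6-yl]methylthio}-1H-tetrazole | c1ccccc1-n1nnnc1SC[C@@H]1[C@@H](C)[C@H](OC2(C)C)[C@H](O2)CC1(C)C | intermediate
17 | corresponding sulfoxide (mixture at sulfur) | c1ccccc1-n1nnnc1S(=O)C[C@@H]1[C@@H](C)[C@H](OC2(C)C)[C@H](O2)CC1(C)C | intermediate (not isolated)
18 | 1-phenyl-5-{[(3R,4S,5R,6R)-3,4-(isopropylidenedioxy)-1,1,5-trimethylcyclohex-6-yl]methylsulfonyl}-1H-tetrazole | c1ccccc1-n1nnnc1S(=O)(=O)C[C@@H]1[C@@H](C)[C@H](OC2(C)C)[C@H](O2)CC1(C)C | intermediate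
19 | crocetin dialdehyde, (all-E)-2,6,11,15-tetramethylhexadeca-2,4,6,8,10,12,14-heptaenedial | O=C/C(C)=C/C=C/C(C)=C/C=C/C=C(C)/C=C/C=C(C)/C=O | starting material
20 | (3R,4S,5R,6R)-3,4-O-isopropylidene-3,4-dihydroxy-5,6-dihydro-8'-apo-β-caroten-8'-al (all-E) | O=C/C(C)=C/C=C/C(C)=C/C=C/C=C(C)/C=C/C=C(C)/C=C/[C@@H]1[C@@H](C)[C@H](OC2(C)C)[C@H](O2)CC1(C)C | intermediate (not isolated)
21 | (3R,4S,5R,6R,3'R,4'S,5'R,6'R)-3,4:3',4'-di-O-isopropylidene-5,6,5',6'-tetrahydro-β,β-carotene-3,4,3',4'-tetrol | CC(/C=C/C=C(C)/C=C/[C@@H]1[C@@H](C)[C@H](OC2(C)C)[C@H](O2)CC1(C)C)=C\C=C\C=C(C)\C=C\C=C(C)\C=C\[C@@H]1[C@@H](C)[C@H](OC2(C)C)[C@H](O2)CC1(C)C | intermediate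
22 | (3R,4S,5R,6R,3'R,4'S,5'R,6'R)-5,6,5',6'-tetrahydro-β,β-carotene-3,4,3',4'-tetrol | CC(/C=C/C=C(C)/C=C/[C@@H]1[C@@H](C)[C@H](O)[C@H](O)CC1(C)C)=C\C=C\C=C(C)\C=C\C=C(C)\C=C\[C@@H]1[C@@H](C)[C@H](O)[C@H](O)CC1(C)C | intermediate
23 | 3,4:3',4'-bis-O-(dibutylstannylene) acetal of 22 | CC(/C=C/C=C(C)/C=C/[C@@H]1[C@@H](C)[C@H](O[Sn]2(CCCC)CCCC)[C@H](O2)CC1(C)C)=C\C=C\C=C(C)\C=C\C=C(C)\C=C\[C@@H]1[C@@H](C)[C@H](O[Sn]2(CCCC)CCCC)[C@H](O2)CC1(C)C | intermediate (not isolated)
24 | (3R,4S,5R,6R,3'R,4'S,5'R,6'R)-5,6,5',6'-tetrahydro-β,β-carotene-3,4,3',4'-tetrol 4,4'-bis(hydrogen sulfate) | CC(/C=C/C=C(C)/C=C/[C@@H]1[C@@H](C)[C@H](OS(=O)(=O)O)[C@H](O)CC1(C)C)=C\C=C\C=C(C)\C=C\C=C(C)\C=C\[C@@H]1[C@@H](C)[C@H](OS(=O)(=O)O)[C@H](O)CC1(C)C | target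

## Step count and least certain steps

Total: 15 steps. Longest linear sequence: 15 steps, from 1 to 24; 15 and 19 are purchased and enter at steps 11 and 13.

**Step 5 (key step).** The most likely failure is incomplete or unselective trapping of the enolate. Proton transfer between enolate and aldolate can move the enolate to C1=C2, from where O3 is lost by β-elimination. Oligomerisation of formaldehyde or a second hydroxymethylation can compete. A mismatch between the rates of aldol addition and of these side reactions is the cause.
Fallback: the route leaves 6 with the same cuprate in the presence of Me3SiCl (THF, −78 °C) and isolates the silyl enol ether (3R,4S,5R)-5-methyl-3,4-(isopropylidenedioxy)-1-(trimethylsilyloxy)cyclohex-1(6)-ene F1. F1 is then hydroxymethylated in a Lewis-acid-catalysed Mukaiyama-type aldol reaction (Yb(OTf)3, aqueous CH2O, THF, rt) in which no basic species is present. The same two bonds and the same facial preferences apply, and the sequence returns to the route at 9.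

**Step 13.** The carbanion of 18 is β-branched and flanked by a quaternary carbon. The likely failures are a slow second olefination, self-condensation of the metallated sulfone, and erosion of E-selectivity at C7=C8 with the conjugated aldehyde.
Fallback: the polarity is reversed, starting from 14 and 19. Oxidation of 14 (Dess–Martin periodinane, NaHCO3, CH2Cl2) would give the aldehyde (3R,4S,5R,6R)-3,4-(isopropylidenedioxy)-1,1,5-trimethylcyclohexane-6-carbaldehyde F2. Reduction of 19 (NaBH4, MeOH/CH2Cl2, 0 °C) would give the diol (all-E)-2,6,11,15-tetramethylhexadeca-2,4,6,8,10,12,14-heptaene-1,16-diol F3, and PPh3·HBr (MeOH, rt) would turn it into the bis(triphenylphosphonium) dibromide F4. A double Wittig reaction of F4 with two equivalents of F2 (NaOMe, MeOH/CH2Cl2, rt), followed by thermal Z-to-E equilibration in hot heptane, returns to the route at 21.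

**Step 14.** Acid-induced stereomutation or degradation of the nonaene may outrun cleavage of the rather robust cis-fused cyclohexane ketals, and the lipophilic substrate is poorly soluble in methanol.
Fallback: the ketal is removed before the polyene exists. Starting from 18, aqueous acetic acid (80%, 50 °C) would give the diol sulfone 1-phenyl-5-{[(3R,4S,5R,6R)-3,4-dihydroxy-1,1,5-trimethylcyclohex-6-yl]methylsulfonyl}-1H-tetrazole F5. Silylation (Et3SiOTf, 2,6-lutidine, CH2Cl2, 0 °C) would give the bis(triethylsilyl) ether F6. Olefination of 19 with F6 under the conditions of step 13 would give the C40 tetrakis(triethylsilyl) ether F7. Buffered fluoride (Bu4NF, AcOH, THF, rt) returns to the route at 22.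

**Step 15.** Regiocontrol may be incomplete (sulfation at O3 or at both oxygens of one ring), and heating during formation of the tin acetal may cause stereomutation of the polyene.
Fallback: the two oxygens are told apart at the ring stage. Starting from 18 by way of the diol sulfone F5:
- silylation of the equatorial O4 (Et3SiCl, imidazole, CH2Cl2, −40 °C) would give the 4-O-triethylsilyl ether F8;
- forcing silylation of the axial O3 (t-BuMe2SiOTf, 2,6-lutidine, CH2Cl2, 0 °C → rt) would give the 3-O-tert-butyldimethylsilyl 4-O-triethylsilyl sulfone F9;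
- olefination of 19 as in step 13 would give the C40 3,3'-bis-O-tert-butyldimethylsilyl 4,4'-bis-O-triethylsilyl ether F10;
- selective cleavage of the triethylsilyl ethers (HF·pyridine, pyridine, THF, 0 °C) would give the 4,4'-diol F11;
- sulfation of the only free hydroxyls (SO3·pyridine, pyridine/DMF, rt) would give the 3,3'-bis-O-silyl 4,4'-bis(hydrogen sulfate) F12;
- Bu4NF (THF, rt) returns to the route at 24.

## Further compounds

F1 | step 5 | (3R,4S,5R)-5-methyl-3,4-(isopropylidenedioxy)-1-(trimethylsilyloxy)cyclohex-1(6)-ene | C[Si](C)(C)OC1=C[C@@H](C)[C@H](OC2(C)C)[C@H](O2)C1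
F2 | step 13 | (3R,4S,5R,6R)-3,4-(isopropylidenedioxy)-1,1,5-trimethylcyclohexane-6-carbaldehyde | O=C[C@@H]1[C@@H](C)[C@H](OC2(C)C)[C@H](O2)CC1(C)C
F3 | step 13 | (all-E)-2,6,11,15-tetramethylhexadeca-2,4,6,8,10,12,14-heptaene-1,16-diol | OC/C(C)=C/C=C/C(C)=C/C=C/C=C(C)/C=C/C=C(C)/CO
F4 | step 13 | (all-E)-2,6,11,15-tetramethylhexadeca-2,4,6,8,10,12,14-heptaene-1,16-diylbis(triphenylphosphonium) dibromide | [Br-].[Br-].c1ccccc1[P+](c1ccccc1)(c1ccccc1)C/C(C)=C/C=C/C(C)=C/C=C/C=C(C)/C=C/C=C(C)/C[P+](c1ccccc1)(c1ccccc1)c1ccccc1
F5 | step 14 | 1-phenyl-5-{[(3R,4S,5R,6R)-3,4-dihydroxy-1,1,5-trimethylcyclohex-6-yl]methylsulfonyl}-1H-tetrazole | c1ccccc1-n1nnnc1S(=O)(=O)C[C@@H]1[C@@H](C)[C@H](O)[C@H](O)CC1(C)C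
F6 | step 14 | 3,4-bis-O-triethylsilyl ether of F5 | c1ccccc1-n1nnnc1S(=O)(=O)C[C@@H]1[C@@H](C)[C@H](O[Si](CC)(CC)CC)[C@H](O[Si](CC)(CC)CC)CC1(C)C
F7 | step 14 | 3,4,3',4'-tetrakis-O-triethylsilyl ether of 22 | CC(/C=C/C=C(C)/C=C/[C@@H]1[C@@H](C)[C@H](O[Si](CC)(CC)CC)[C@H](O[Si](CC)(CC)CC)CC1(C)C)=C\C=C\C=C(C)\C=C\C=C(C)\C=C\[C@@H]1[C@@H](C)[C@H](O[Si](CC)(CC)CC)[C@H](O[Si](CC)(CC)CC)CC1(C)C
F8 | step 15 | 4-O-triethylsilyl ether of F5 (3-OH free) | c1ccccc1-n1nnnc1S(=O)(=O)C[C@@H]1[C@@H](C)[C@H](O[Si](CC)(CC)CC)[C@H](O)CC1(C)C
F9 | step 15 | 3-O-tert-butyldimethylsilyl 4-O-triethylsilyl ether of F5 | c1ccccc1-n1nnnc1S(=O)(=O)C[C@@H]1[C@@H](C)[C@H](O[Si](CC)(CC)CC)[C@H](O[Si](C)(C)C(C)(C)C)CC1(C)C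
F10 | step 15 | 3,3'-bis-O-tert-butyldimethylsilyl 4,4'-bis-O-triethylsilyl ether of 22 | CC(/C=C/C=C(C)/C=C/[C@@H]1[C@@H](C)[C@H](O[Si](CC)(CC)CC)[C@H](O[Si](C)(C)C(C)(C)C)CC1(C)C)=C\C=C\C=C(C)\C=C\C=C(C)\C=C\[C@@H]1[C@@H](C)[C@H](O[Si](CC)(CC)CC)[C@H](O[Si](C)(C)C(C)(C)C)CC1(C)C
F11 | step 15 | 3,3'-bis-O-tert-butyldimethylsilyl ether of 22 (4,4'-diol) | CC(/C=C/C=C(C)/C=C/[C@@H]1[C@@H](C)[C@H](O)[C@H](O[Si](C)(C)C(C)(C)C)CC1(C)C)=C\C=C\C=C(C)\C=C\C=C(C)\C=C\[C@@H]1[C@@H](C)[C@H](O)[C@H](O[Si](C)(C)C(C)(C)C)CC1(C)C
F12 | step 15 | 3,3'-bis-O-tert-butyldimethylsilyl ether of 24 | CC(/C=C/C=C(C)/C=C/[C@@H]1[C@@H](C)[C@H](OS(=O)(=O)O)[C@H](O[Si](C)(C)C(C)(C)C)CC1(C)C)=C\C=C\C=C(C)\C=C\C=C(C)\C=C\[C@@H]1[C@@H](C)[C@H](OS(=O)(=O)O)[C@H](O[Si](C)(C)C(C)(C)C)CC1(C)C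
A1 | alternative 1 | 2,2,2-trifluoroethyl (1S,2S)-2,6,6-trimethylcyclohex-3-ene-1-carboxylate (cis, endo adduct) | O=C(OCC(F)(F)F)[C@H]1[C@@H](C)C=CCC1(C)C
A2 | alternative 1 | (E)-penta-1,3-diene | C=C/C=C/C
A3 | alternative 1 | 2,2,2-trifluoroethyl 3-methylbut-2-enoate | CC(C)=CC(=O)OCC(F)(F)F
A4 | alternative 1 | 2,2,2-trifluoroethyl (1R,2S)-2,6,6-trimethylcyclohex-3-ene-1-carboxylate (trans epimer) | O=C(OCC(F)(F)F)[C@@H]1[C@@H](C)C=CCC1(C)C
A5 | alternative 2 | 3,4,3',4'-tetrakis-O-tert-butyldimethylsilyl ether of 22 | CC(/C=C/C=C(C)/C=C/[C@@H]1[C@@H](C)[C@H](O[Si](C)(C)C(C)(C)C)[C@H](O[Si](C)(C)C(C)(C)C)CC1(C)C)=C\C=C\C=C(C)\C=C\C=C(C)\C=C\[C@@H]1[C@@H](C)[C@H](O[Si](C)(C)C(C)(C)C)[C@H](O[Si](C)(C)C(C)(C)C)CC1(C)C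
A6 | alternative 2 | (3R,4S,5R,6R)-6-[(E)-but-1-en-3-ynyl]-3,4-bis(tert-butyldimethylsilyloxy)-1,1,5-trimethylcyclohexane | C#C/C=C/[C@@H]1[C@@H](C)[C@H](O[Si](C)(C)C(C)(C)C)[C@H](O[Si](C)(C)C(C)(C)C)CC1(C)C
A7 | alternative 2 | (all-E)-1,10-diiodo-3,8-dimethyldeca-1,3,5,7,9-pentaene | I/C=C/C(C)=C/C=C/C=C(C)/C=C/I
A8 | alternative 3 | 3-[(1R,6S)-2,2,6-trimethyl-4-oxocyclohexane-1-carbonyl]oxazolidin-2-one (trans) | O=C(N1CCOC1=O)[C@@H]1[C@@H](C)CC(=O)CC1(C)C
A9 | alternative 3 | 4-methyl-2-(trimethylsilyloxy)penta-1,3-diene | CC(C)=CC(=C)O[Si](C)(C)C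
A10 | alternative 3 | (E)-3-(but-2-enoyl)oxazolidin-2-one | C/C=C/C(=O)N1CCOC1=O
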